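**Plan**

- Locants: phthalide C1 (C=O), O2, C3, C3a, C4–C7, C7a; spiroacetal O1'', C2'' (CH3), C3'', C4'', C5'' (spiro), O6'', C7'' (chain), C8'', C9''.
- Retrosynthetic cuts, in order: O1''–C5'' (back to a hydroxy enol ether), O6''–C5'' (back to an alkynol), C8''–C9'' (epoxide plus acetylide), then C3a–C4, C7–C7a and C1–O2 together (Alder–Rickert reaction with lactonization), last C3–C3a (aldehyde plus propiolate).
- Enabling feature: in the benzene ring C3a–C7a the methoxy groups sit meta at C5 and C7, and the adjacent carbons C7a (bearing the C1 carbonyl) and C3a (bearing the C3 carbinol) are a masked 4-hydroxy-2-ynoate. The ring therefore divides into 1,3-dimethoxycyclohexa-1,3-diene (C4 to C7) and an alkyne (C3a, C7a), and the lactone ring C1–O2–C3–C3a–C7a closes once the arene exists.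
- Forward order: benzene and lactone rings together, chain joined at C8''–C9'', ring O6''–C7''–C8''–C9''–C5'' by cycloisomerization, ring O1''–C2''–C3''–C4''–C5'' last.
- Stereochemistry: C2'' is bought with (S)-propylene oxide, C7'' comes from a hydrolytic kinetic resolution, C3 from a Zn-ProPhenol alkynylation, and C5'' is set last under kinetic control by a chiral Brønsted acid.

Key step: step 6

Assumption: the antipode named for the chiral ligand in step 3 is that expected to give the stated configuration; it would be checked in a pilot run and replaced by its mirror image if the sense of induction were reversed. The antipode of the chiral acid that leads to the stated configuration in step 13 would be assigned by a pilot run.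

**Route**

Step 1
Reactants: 1 rac-1,2-epoxy-9-decene
Product: 2 (S)-1,2-epoxy-9-decene
Conditions: (S,S)-(salen)Co(III)OAc (0.5 mol %), H2O (0.55 equiv), neat, 0 °C → rt; epoxide distilled from the diol
Reagents that add atoms: none
Why: In the hydrolytic kinetic resolution the (S,S)-cobalt–salen catalyst hydrolyses the (R)-epoxide by cooperative bimetallic ring opening much faster than the (S)-epoxide, so running slightly past half conversion should leave the (S)-epoxide (future C7'') in high enantiopurity while the remote alkene is inert.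

Step 2
Reactants: 2 (S)-1,2-epoxy-9-decene
Product: 4 7-[(2S)-oxiran-2-yl]heptanal, via 3-{6-[(2S)-oxiran-2-yl]hexyl}-1,2,4-trioxolane 3 (not isolated)
Conditions: O3, CH2Cl2, −78 °C; then PPh3, −78 °C → rt
Reagents that add atoms: ozone, O=[O+][O-]
Why: Ozonolysis (Criegee sequence of cycloaddition, cycloreversion and recombination to the 1,2,4-trioxolane) followed by phosphine reduction cleaves the only C=C bond to the aldehyde, and the epoxide is inert to ozone and to triphenylphosphine at these temperatures.

Step 3
Reactants: 4 7-[(2S)-oxiran-2-yl]heptanal; 5 methyl propiolate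
Product: 7 methyl (4R)-4-hydroxy-10-[(2S)-oxiran-2-yl]dec-2-ynoate, via methyl 3-(methylzincio)prop-2-ynoate 6 (not isolated)
Conditions: (S,S)-ProPhenol (20 mol %), Ph3P=O (40 mol %), Me2Zn (3 equiv), 5 (3 equiv), toluene, 0–4 °C; slow addition of 4; aq. NH4Cl
Reagents that add atoms: none
Why: In the Zn-ProPhenol-catalysed asymmetric alkynylation the dinuclear zinc complex holds the aldehyde and the zinc acetylide in one chiral pocket and delivers the alkynyl group to the Si face, which sets the (4R) carbinol (future C3), while slow addition of the aldehyde suppresses the uncatalysed pathway and the epoxide is not opened by alkylzinc species at this temperature.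

Step 4
Reactants: 8 1,3-dimethoxybenzene
Product: 9 1,5-dimethoxycyclohexa-1,4-diene
Conditions: Li, NH3(l), THF, t-BuOH, −78 → −33 °C; MeOH then water, pentane extraction
Reagents that add atoms: none
Why: Birch reduction of the electron-rich arene protonates the radical anion and the cyclohexadienyl anion at C2 and C5, so both methoxy groups remain on the two non-conjugated double bonds, as is standard for resorcinol dimethyl ether.

Step 5
Reactants: 9 1,5-dimethoxycyclohexa-1,4-diene
Product: 10 1,3-dimethoxycyclohexa-1,3-diene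
Conditions: t-BuOK (0.2 equiv), DMSO, rt; water, pentane extraction, distillation
Reagents that add atoms: none
Why: Base-catalysed prototropic isomerization through the pentadienyl anion (deprotonation at the CH2 between the two methoxy-bearing carbons, reprotonation at a terminus) should move the equilibrium to the conjugated diene that keeps both methoxy groups on sp2 carbons, and any residual 9 is an inert diluent in the next step.

Step 6
Reactants: 7 methyl (4R)-4-hydroxy-10-[(2S)-oxiran-2-yl]dec-2-ynoate; 10 1,3-dimethoxycyclohexa-1,3-diene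
Product: 13 (3R)-5,7-dimethoxy-3-{6-[(2S)-oxiran-2-yl]hexyl}phthalide [phthalide = 2-benzofuran-1(3H)-one], via methyl 3-{(1R)-1-hydroxy-7-[(2S)-oxiran-2-yl]heptyl}-1,5-dimethoxybicyclo[2.2.2]octa-2,5-diene-2-carboxylate 11 (not isolated), via methyl 2-{(1R)-1-hydroxy-7-[(2S)-oxiran-2-yl]heptyl}-4,6-dimethoxybenzoate 12 (not isolated)
Conditions: 10 (5 equiv), neat, BHT (cat.), silanised sealed tube, Ar, 160–170 °C; excess 10 removed in vacuo
Reagents that add atoms: none
Why: The electron-rich diene 10 adds across the ynoate of 7 in a normal-demand Diels–Alder reaction to give the bicyclo[2.2.2]octa-2,5-diene 11, which loses its saturated CH2–CH2 bridge as ethylene by retro-Diels–Alder reaction and so becomes the benzoate 12 irreversibly; the C3 hydroxyl, unable to reach the ester across the linear alkyne, then sits ortho to it and is acylated with loss of methanol. The closest known reaction type is the Alder–Rickert synthesis of 2,4-dioxygenated benzoates and 5,7-dialkoxyphthalides from 2-alkynoates (4-hydroxy-2-alkynoates included) and 1,3-dialkoxycyclohexa-1,3-dienes. The benzene ring closes by [4+2] cycloaddition (bonds C4–C3a and C7–C7a) followed by [4+2] cycloreversion, and the lactone ring closes by 5-exo-trig addition–elimination of O2 at C1. No stereocentre is created: the bridgehead centres of 11 are erased on aromatisation and C3 keeps its (R) configuration because none of its bonds is broken. The step needs regioselectivity for the 5,7- over the 4,6-dimethoxy pattern, which is secured because the unsubstituted diene terminus, the most nucleophilic carbon through donation from both methoxy groups, bonds to the β-carbon of the ynoate (future C3a) and so places the methoxy-bearing terminus next to the ester carbon (future C7a). It also needs chemoselectivity, which is secured because the ynoate is the only electron-poor π bond and the terminal epoxide and the alkyl chain are inert to neutral, anhydrous heat in excess enol ether.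

Step 7
Reactants: 14 (S)-propylene oxide; 15 1-(trimethylsilyl)propyne
Product: 17 (2S)-6-(trimethylsilyl)hex-5-yn-2-ol, via 3-lithio-1-(trimethylsilyl)propyne 16 (not isolated)
Conditions: 15, n-BuLi, TMEDA, Et2O, −5 °C; then 14, −78 °C → rt; aq. NH4Cl
Reagents that add atoms: none
Why: Propargylic lithiation gives an anion that the silyl cap keeps from reacting as an allene, and its SN2 opening of the epoxide at the unsubstituted carbon leaves the C–O bond of the stereocentre (future C2'') untouched, so the (S) configuration of the purchased epoxide is carried over.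

Step 8
Reactants: 17 (2S)-6-(trimethylsilyl)hex-5-yn-2-ol
Product: 18 tert-butyldimethyl{[(2S)-6-(trimethylsilyl)hex-5-yn-2-yl]oxy}silane
Conditions: TBSCl, imidazole, DMF, rt
Reagents that add atoms: tert-butyldimethylsilyl chloride, CC(C)(C)[Si](C)(C)Cl
Why: Imidazole-promoted silylation of a secondary alcohol gives a TBS ether that withstands the acetylide, Lewis acid and palladium steps and can later be removed by fluoride without acid.

Step 9
Reactants: 18 tert-butyldimethyl{[(2S)-6-(trimethylsilyl)hex-5-yn-2-yl]oxy}silane
Product: 19 tert-butyl[(2S)-hex-5-yn-2-yloxy]dimethylsilane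
Conditions: K2CO3 (cat.), MeOH, rt
Reagents that add atoms: none
Why: Methoxide-mediated protodesilylation cleaves the C(sp)–Si bond selectively, the hindered TBS ether being inert to K2CO3 in methanol.

Step 10
Reactants: 13 (3R)-5,7-dimethoxy-3-{6-[(2S)-oxiran-2-yl]hexyl}phthalide; 19 tert-butyl[(2S)-hex-5-yn-2-yloxy]dimethylsilane
Product: 21 (3R)-3-[(7S,13S)-13-(tert-butyldimethylsilyloxy)-7-hydroxytetradec-9-yn-1-yl]-5,7-dimethoxyphthalide, via {(5S)-5-[(tert-butyldimethylsilyl)oxy]hex-1-yn-1-yl}lithium 20 (not isolated)
Conditions: 19 (2 equiv), n-BuLi, THF, −78 °C; BF3·OEt2, −78 °C; then 13 in THF, −78 °C; aq. NH4Cl at −78 °C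
Reagents that add atoms: none
Why: In the Yamaguchi–Hirao alkynylation the BF3-activated lithium acetylide is a weakly basic nucleophile that opens the terminal epoxide at its CH2 carbon (C8'') by SN2 without touching the C7''–O bond, so the (S) centre is retained, while the electron-rich, ortho-flanked phthalide carbonyl and the C3–H should be left alone at −78 °C.

Step 11
Reactants: 21 (3R)-3-[(7S,13S)-13-(tert-butyldimethylsilyloxy)-7-hydroxytetradec-9-yn-1-yl]-5,7-dimethoxyphthalide
Product: 22 (3R)-3-{6-[(2S)-5-{(3S)-3-[(tert-butyldimethylsilyl)oxy]butyl}-2,3-dihydrofuran-2-yl]hexyl}-5,7-dimethoxyphthalide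
Conditions: PdCl2(PhCN)2 (5 mol %), anhydrous THF, rt; Et3N quench, filtration through basic alumina
Reagents that add atoms: none
Why: Pd(II)-catalysed cycloisomerization of a 3-alkyn-1-ol proceeds by anti-oxypalladation of the activated alkyne by the free hydroxyl in the 5-endo-dig mode (4-exo is strained and the silyl ether oxygen is not nucleophilic) and protodepalladation, which gives the endocyclic enol ether without touching a stereocentre, and the aprotic medium with amine quench guards against hydrolysis.

Step 12
Reactants: 22 (3R)-3-{6-[(2S)-5-{(3S)-3-[(tert-butyldimethylsilyl)oxy]butyl}-2,3-dihydrofuran-2-yl]hexyl}-5,7-dimethoxyphthalide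
Product: 23 (3R)-3-{6-[(2S)-5-[(3S)-3-hydroxybutyl]-2,3-dihydrofuran-2-yl]hexyl}-5,7-dimethoxyphthalide
Conditions: TBAF (1 M in THF), THF, 0 °C → rt; aq. NaHCO3; basic alumina, eluent with 1% Et3N
Reagents that add atoms: none
Why: Fluoride cleaves the Si–O bond through a pentacoordinate silicate under basic conditions to which the enol ether, the lactone and the stereocentres are stable, so the C2'' hydroxyl is freed without any acid that could trigger an uncontrolled spirocyclization.

Step 13
Reactants: 23 (3R)-3-{6-[(2S)-5-[(3S)-3-hydroxybutyl]-2,3-dihydrofuran-2-yl]hexyl}-5,7-dimethoxyphthalide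
Product: 24 (3R)-5,7-dimethoxy-3-{6-[(2S,5R,7S)-2-methyl-1,6-dioxaspiro[4.4]nonan-7-yl]hexyl}phthalide (CNP0380736.1)
Conditions: C2-symmetric imidodiphosphoric acid with 3,3'-bis(2,4,6-triethylphenyl)-BINOL backbones (5 mol %; catalyst enantiomer chosen for the (5''R) spiro centre), 4 Å MS, MTBE, −35 °C; Et3N quench; Et3N-deactivated silica
Reagents that add atoms: none
Why: In this chiral Brønsted acid-catalysed kinetic spiroacetalization of a hydroxy enol ether, protonation at C9'' gives an oxocarbenium ion paired with the confined chiral anion, and 5-exo-trig attack of O1'' on the face of C5'' anti to the C7'' chain should set the (5''R) spiro centre (E,E isomer) under catalyst control, the weak acid and low temperature preventing re-ionisation to the equally stable epimer.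

**Compound list**

1 | rac-1,2-epoxy-9-decene [2-(oct-7-en-1-yl)oxirane] | C=CCCCCCCC1CO1 | starting material
2 | (S)-1,2-epoxy-9-decene [(2S)-2-(oct-7-en-1-yl)oxirane] | C=CCCCCCC[C@H]1CO1 | intermediate
3 | 3-{6-[(2S)-oxiran-2-yl]hexyl}-1,2,4-trioxolane (secondary ozonide, both C3 epimers) | C1OOC(CCCCCC[C@H]2CO2)O1 | intermediate (not isolated)
4 | 7-[(2S)-oxiran-2-yl]heptanal | O=CCCCCCC[C@H]1CO1 | intermediate
5 | methyl propiolate | C#CC(=O)OC | starting material
6 | methyl 3-(methylzincio)prop-2-ynoate | C[Zn]C#CC(=O)OC | intermediate (not isolated)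
7 | methyl (4R)-4-hydroxy-10-[(2S)-oxiran-2-yl]dec-2-ynoate | COC(=O)C#C[C@@H](CCCCCC[C@H]1CO1)O | intermediate
8 | 1,3-dimethoxybenzene | COc1cccc(OC)c1 | starting material
9 | 1,5-dimethoxycyclohexa-1,4-diene | COC1=CCC=C(OC)C1 | intermediate
10 | 1,3-dimethoxycyclohexa-1,3-diene | COC1=CC(OC)=CCC1 | intermediate
11 | methyl 3-{(1R)-1-hydroxy-7-[(2S)-oxiran-2-yl]heptyl}-1,5-dimethoxybicyclo[2.2.2]octa-2,5-diene-2-carboxylate (both bridgehead diastereomers) | COC12CCC(C(OC)=C1)C([C@H](O)CCCCCC[C@H]3CO3)=C2C(=O)OC | intermediate (not isolated)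
12 | methyl 2-{(1R)-1-hydroxy-7-[(2S)-oxiran-2-yl]heptyl}-4,6-dimethoxybenzoate | COC(=O)c1c(OC)cc(OC)cc1[C@H](O)CCCCCC[C@H]2CO2 | intermediate (not isolated)
13 | (3R)-5,7-dimethoxy-3-{6-[(2S)-oxiran-2-yl]hexyl}phthalide | COc1cc(OC)c2c(c1)[C@@H](CCCCCC[C@H]1CO1)OC2=O | intermediate
14 | (S)-propylene oxide | C[C@H]1CO1 | starting material
15 | 1-(trimethylsilyl)propyne | CC#C[Si](C)(C)C | starting material
16 | 3-lithio-1-(trimethylsilyl)propyne | [Li]CC#C[Si](C)(C)C | intermediate (not isolated)
17 | (2S)-6-(trimethylsilyl)hex-5-yn-2-ol | C[C@H](O)CCC#C[Si](C)(C)C | intermediate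
18 | tert-butyldimethyl{[(2S)-6-(trimethylsilyl)hex-5-yn-2-yl]oxy}silane | C[C@H](O[Si](C)(C)C(C)(C)C)CCC#C[Si](C)(C)C | intermediate
19 | tert-butyl[(2S)-hex-5-yn-2-yloxy]dimethylsilane | C#CCC[C@H](C)O[Si](C)(C)C(C)(C)C | intermediate
20 | {(5S)-5-[(tert-butyldimethylsilyl)oxy]hex-1-yn-1-yl}lithium | [Li]C#CCC[C@H](C)O[Si](C)(C)C(C)(C)C | intermediate (not isolated)
21 | (3R)-3-[(7S,13S)-13-(tert-butyldimethylsilyloxy)-7-hydroxytetradec-9-yn-1-yl]-5,7-dimethoxyphthalide | COc1cc(OC)c2c(c1)[C@@H](CCCCCC[C@H](O)CC#CCC[C@H](C)O[Si](C)(C)C(C)(C)C)OC2=O | intermediate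
22 | (3R)-3-{6-[(2S)-5-{(3S)-3-[(tert-butyldimethylsilyl)oxy]butyl}-2,3-dihydrofuran-2-yl]hexyl}-5,7-dimethoxyphthalide | COc1cc(OC)c2c(c1)[C@@H](CCCCCC[C@H]1CC=C(CC[C@H](C)O[Si](C)(C)C(C)(C)C)O1)OC2=O | intermediate
23 | (3R)-3-{6-[(2S)-5-[(3S)-3-hydroxybutyl]-2,3-dihydrofuran-2-yl]hexyl}-5,7-dimethoxyphthalide | COc1cc(OC)c2c(c1)[C@@H](CCCCCC[C@H]1CC=C(CC[C@H](C)O)O1)OC2=O | intermediate
24 | (3R)-5,7-dimethoxy-3-{6-[(2S,5R,7S)-2-methyl-1,6-dioxaspiro[4.4]nonan-7-yl]hexyl}phthalide | COc1cc(OC)c2c(c1)[C@@H](CCCCCC[C@H]1CC[C@@]3(CC[C@H](C)O3)O1)OC2=O | target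

**Step count and risks**

Total step count: 13 steps. Longest linear sequence: 8 steps (steps 1, 2, 3, 6, 10, 11, 12, 13, from 1).

Steps most likely to fail:

Step 13. The chiral acid may give insufficient facial control at the oxocarbenium ion, since the C7'' and C2'' substituents are remote and the two spiro epimers are close in energy. The hydroxy enol ether may also cyclise non-selectively or hydrolyse during handling. The fallback gives up kinetic control and sets out from 21. Desilylation with TBAF in THF would give the alkynediol (3R)-3-[(7S,13S)-7,13-dihydroxytetradec-9-yn-1-yl]-5,7-dimethoxyphthalide F1. Pd(II)- or Au(I)-catalysed double hydroalkoxylation of the alkyne (PdCl2(PhCN)2 in MeCN–THF, or AuCl with PPTS in CH2Cl2) would then form both acetal rings under thermodynamic control. This would give 24 together with its spiro epimer (3R)-5,7-dimethoxy-3-{6-[(2S,5S,7S)-2-methyl-1,6-dioxaspiro[4.4]nonan-7-yl]hexyl}phthalide F2. The two would be separated by chromatography and the unwanted epimer re-equilibrated with PPTS in CH2Cl2 and recycled. The fallback comes back to the route at 24.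

Step 10. The acetylide may add to the lactone carbonyl, or deprotonate C3–H and erode its configuration, in competition with epoxide opening. The fallback moves the epoxide opening ahead of lactone formation and sets out from 2 and 19. The lithium acetylide 20 with BF3·OEt2 (THF, −78 °C) would open the lactone-free epoxide 2 to the enynol (9S,15S)-15-(tert-butyldimethylsilyloxy)hexadec-1-en-11-yn-9-ol F3. Lemieux–Johnson oxidation (OsO4 cat., NaIO4, 2,6-lutidine, dioxane–water) would cleave the alkene in preference to the alkyne and give (8S,14S)-14-(tert-butyldimethylsilyloxy)-8-hydroxypentadec-10-ynal F4. Zn-ProPhenol alkynylation with 5, with one extra equivalent of Me2Zn for the free hydroxyl, would give methyl (4R,11S,17S)-17-(tert-butyldimethylsilyloxy)-4,11-dihydroxyoctadeca-2,13-diynoate F5. Heating F5 with 10 as in step 6 would pass through methyl 3-[(1R,8S,14S)-14-(tert-butyldimethylsilyloxy)-1,8-dihydroxypentadec-10-yn-1-yl]-1,5-dimethoxybicyclo[2.2.2]octa-2,5-diene-2-carboxylate F6 and methyl 2-[(1R,8S,14S)-14-(tert-butyldimethylsilyloxy)-1,8-dihydroxypentadec-10-yn-1-yl]-4,6-dimethoxybenzoate F7, neither isolated, the unactivated internal alkyne being no dienophile. The fallback comes back to the route at 21.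

Step 3. Enantiofacial selectivity may be low with an unbranched aliphatic aldehyde, and zinc species may open the epoxide by Lewis acid activation. The fallback replaces the catalytic addition by a reagent-controlled ketone reduction and sets out from 4 and 5. Lithium methyl propiolate F8 (from 5 with LiHMDS, THF, −90 °C) would add to 4 at −78 °C to give methyl (4RS)-4-hydroxy-10-[(2S)-oxiran-2-yl]dec-2-ynoate F9. Dess–Martin oxidation buffered with NaHCO3 would give methyl 4-oxo-10-[(2S)-oxiran-2-yl]dec-2-ynoate F10. Midland reduction with (R)-Alpine-Borane, prepared from (+)-α-pinene, would deliver hydride to the ynone with the alkynyl group as the small substituent and give the (4R) carbinol. The fallback comes back to the route at 7.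

**Further compounds**

F1 | step 13 | (3R)-3-[(7S,13S)-7,13-dihydroxytetradec-9-yn-1-yl]-5,7-dimethoxyphthalide | COc1cc(OC)c2c(c1)[C@@H](CCCCCC[C@H](O)CC#CCC[C@H](C)O)OC2=O
F2 | step 13 | (3R)-5,7-dimethoxy-3-{6-[(2S,5S,7S)-2-methyl-1,6-dioxaspiro[4.4]nonan-7-yl]hexyl}phthalide | COc1cc(OC)c2c(c1)[C@@H](CCCCCC[C@H]1CC[C@]3(CC[C@H](C)O3)O1)OC2=O
F3 | step 10 | (9S,15S)-15-(tert-butyldimethylsilyloxy)hexadec-1-en-11-yn-9-ol | C=CCCCCCC[C@H](O)CC#CCC[C@H](C)O[Si](C)(C)C(C)(C)C
F4 | step 10 | (8S,14S)-14-(tert-butyldimethylsilyloxy)-8-hydroxypentadec-10-ynal | O=CCCCCCC[C@H](O)CC#CCC[C@H](C)O[Si](C)(C)C(C)(C)C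
F5 | step 10 | methyl (4R,11S,17S)-17-(tert-butyldimethylsilyloxy)-4,11-dihydroxyoctadeca-2,13-diynoate | COC(=O)C#C[C@@H](CCCCCC[C@H](O)CC#CCC[C@H](C)O[Si](C)(C)C(C)(C)C)O
F6 | step 10 | methyl 3-[(1R,8S,14S)-14-(tert-butyldimethylsilyloxy)-1,8-dihydroxypentadec-10-yn-1-yl]-1,5-dimethoxybicyclo[2.2.2]octa-2,5-diene-2-carboxylate | COC12CCC(C(OC)=C1)C([C@H](O)CCCCCC[C@H](O)CC#CCC[C@H](C)O[Si](C)(C)C(C)(C)C)=C2C(=O)OC
F7 | step 10 | methyl 2-[(1R,8S,14S)-14-(tert-butyldimethylsilyloxy)-1,8-dihydroxypentadec-10-yn-1-yl]-4,6-dimethoxybenzoate | COC(=O)c1c(OC)cc(OC)cc1[C@H](O)CCCCCC[C@H](O)CC#CCC[C@H](C)O[Si](C)(C)C(C)(C)C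
F8 | step 3 | lithium methyl propiolate [methyl 3-lithioprop-2-ynoate] | [Li]C#CC(=O)OC
F9 | step 3 | methyl (4RS)-4-hydroxy-10-[(2S)-oxiran-2-yl]dec-2-ynoate | COC(=O)C#CC(O)CCCCCC[C@H]1CO1
F10 | step 3 | methyl 4-oxo-10-[(2S)-oxiran-2-yl]dec-2-ynoate | COC(=O)C#CC(=O)CCCCCC[C@H]1CO1
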